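## Retrosynthetic overview

- Target ⇐ late α′-hydroxylation at C2 of the 2-deoxy enone; the isopropylidene enone ⇐ Mukaiyama-type condensation of a regiodefined ring B silyl enol ether with acetone dimethyl ketal.
- 7β,8β-Diacetate ⇐ α-face hydride reduction of a C7 enone plus Mitsunobu inversion of an 8α-ketol, both steered by the cis ring fusion.
- cis-Fused core ⇐ one-pot radical annulation: an α-keto radical adds to C8a of a linear silyl dienol ether, the silyloxyallyl radical closes C4a–C5 (6-endo), then bromine transfer and loss of HBr.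
- Ring order: ring B is bought as (R)-5-methylcyclohex-2-en-1-one, whose methyl stereocentre controls all others; ring A is built onto it in the key step from 1-bromo-3-methylbut-3-en-2-one.

Assumption: (R)-5-methylcyclohex-2-en-1-one is taken as a purchasable single enantiomer (eight non-hydrogen atoms).

Convention: bicyclic compounds carry the target's locants (C1 methyl-bearing carbon, C2 carbinol, C3 ketone, C4 isopropylidene carbon, C4a/C8a ring fusion, C6 vinylic-methyl carbon, C7/C8 acetoxy carbons). Ring B is C1–C4/C4a/C8a and ring A is C4a–C8a. β is the face of the C7/C8 acetoxy groups; α is the face of H-4a, H-8a and the C1 methyl.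

## Route

Step 1
Reactants: 1 3-methylbut-3-en-2-one
Product: 3 1-bromo-3-methylbut-3-en-2-one, via silyl dienol ether 2 (not isolated)
Conditions: TMSOTf, Et3N, Et2O, 0 °C; then NBS, THF, −78 → 0 °C; used crude, BHT-stabilised
Reagents that add atoms: N-bromosuccinimide, O=C1CCC(=O)N1Br
Why: Soft enolisation can only take place at the acetyl methyl, and NBS brominates the terminus of the resulting silyl enol ether (silyl enol ether α-bromination), leaving the isopropenyl group intact; no stereocentre is formed.

Step 2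
Reactants: 4 (R)-5-methylcyclohex-2-en-1-one
Product: 6 (5S)-1-(tert-butyldimethylsilyloxy)-5-methylcyclohexa-1,3-diene, via potassium dienolate 5 (not isolated)
Conditions: KN(SiMe3)2 (1.1 equiv), THF, −78 → 0 °C, 1 h; then TBSCl, DMPU, −78 → 23 °C
Reagents that add atoms: tert-butyldimethylsilyl chloride, CC(C)(C)[Si](C)(C)Cl
Why: Under equilibrating conditions (proton shuttling through HN(SiMe3)2) the enolate mixture funnels to the more delocalised γ-deprotonated dienolate, the thermodynamic dienolate of an enone, and O-silylation gives the linear dienol ether (thermodynamic silyl dienol ether formation); the methyl-bearing stereocentre is not acidic and is untouched.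

Step 3
Reactants: 6 (5S)-1-(tert-butyldimethylsilyloxy)-5-methylcyclohexa-1,3-diene; 3 1-bromo-3-methylbut-3-en-2-one
Product: 8 cis-fused ring A enone with ring B silyl enol ether (3-OTBS; 1α-Me; 4aα-H; 8aα-H), via tertiary bromide 7 (not isolated)
Conditions: CuBr (5 mol%), tris(2-pyridylmethyl)amine (5 mol%), copper wire (zerovalent copper), MeCN–PhMe, 23 °C, 3 (1.3 equiv) added over 8 h; then DBU, 50 °C
Reagents that add atoms: none
Why: Proposed new method: monovalent copper abstracts bromine from 3 to give an electrophilic α-keto radical that adds to the electron-rich diene terminus C8a of 6 anti to the pseudoaxial C1 methyl; the resulting silyloxyallyl radical closes ring A by 6-endo attack of C4a on the β-carbon (C5) of the pendant vinyl ketone from the face of the C8a tether (hence the cis fusion and a regiodefined C3=C4 silyl enol ether); the tertiary α-keto radical is capped by bromine transfer from CuBr2 to give 7, which loses HBr with DBU to the conjugated enone; slow addition keeps divalent copper and 3 low so that cyclisation outruns oxidation of the allyl radical; the closest known chemistry is copper-catalysed atom-transfer radical addition/cyclisation (Kharasch type), radical γ-alkylation of silyl dienol ethers by α-bromo ketones and 6-endo cyclisation onto in-chain vinyl ketones, here merged into one annulation.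

Step 4
Reactants: 8 cis-fused ring A enone with ring B silyl enol ether
Product: 10 8α-hydroxy enone, via sodium enolate 9 (not isolated)
Conditions: NaN(SiMe3)2, THF, −78 °C; 3-phenyl-2-(phenylsulfonyl)oxaziridine, −78 °C; AcOH quench
Reagents that add atoms: 3-phenyl-2-(phenylsulfonyl)oxaziridine, O=S(=O)(c1ccccc1)N1OC1c1ccccc1
Why: Davis hydroxylation of the kinetic α′-enolate of the only ketone present; the C8a–C1 bond is axial on ring A and blocks the β-face of C8, so oxygen enters axially from the α-face to give the 8α-ol, which is the epimer needed for inversion in step 5.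

Step 5
Reactants: 10 8α-hydroxy enone
Product: 11 8β-acetoxy enone
Conditions: PPh3, DIAD, AcOH, PhMe, 0 → 23 °C
Reagents that add atoms: acetic acid, CC(=O)O
Why: Mitsunobu esterification: acetate displaces the axial, carbonyl-activated 8α-oxyphosphonium group by SN2 with inversion to the equatorial 8β-acetate, and no antiperiplanar β-hydrogen is available for elimination.

Step 6
Reactants: 11 8β-acetoxy enone
Product: 12 7β-hydroxy 8β-acetate
Conditions: NaBH4, CeCl3·7H2O, MeOH, −78 °C
Reagents that add atoms: none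
Why: Luche 1,2-reduction: the axial C8a–C1 bond is syn-axial to the β-face trajectory at C7, so hydride enters from the α-face and gives the 7β-allylic alcohol cis to the 8β-acetate; the silyl enol ether and ester survive at −78 °C, and any 1,2-acetyl shift is irrelevant after step 7.

Step 7
Reactants: 12 7β-hydroxy 8β-acetate
Product: 13 7β,8β-diacetate with ring B silyl enol ether
Conditions: Ac2O, pyridine, DMAP (cat.), CH2Cl2, 0 → 23 °C
Reagents that add atoms: acetic anhydride, CC(=O)OC(C)=O
Why: DMAP-catalysed acylation of the allylic alcohol with retention; no stereocentre changes.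

Step 8
Reactants: 13 7β,8β-diacetate with ring B silyl enol ether; 14 2,2-dimethoxypropane
Product: 16 isopropylidene enone (2-deoxy target), via methoxy ketone 15 (not isolated)
Conditions: TMSOTf (0.2 equiv), CH2Cl2, −78 °C; then DBU, 0 → 40 °C
Reagents that add atoms: none
Why: Noyori-type Mukaiyama aldol addition of the C3 silyl enol ether to the methoxycarbenium ion from the ketal forms the C4–CMe2OMe bond regiospecifically, and E1cB loss of methanol gives the conjugated isopropylidene enone; the C4 stereocentre is transient, and the C3 ketone is unmasked only after the ring A ketone has been reduced.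

Step 9
Reactants: 16 isopropylidene enone (2-deoxy target)
Product: 18 target, via sodium enolate 17 (not isolated)
Conditions: NaN(SiMe3)2 (1.05 equiv), THF, −78 °C; 3-phenyl-2-(phenylsulfonyl)oxaziridine; AcOH quench; then DBU (0.1 equiv), CH2Cl2, 0 °C
Reagents that add atoms: 3-phenyl-2-(phenylsulfonyl)oxaziridine, O=S(=O)(c1ccccc1)N1OC1c1ccccc1
Why: Davis hydroxylation of the kinetic α′-enolate (C2 is the only enolisable α-carbon of the C3 ketone, and the ketone is deprotonated far faster than the acetates at −78 °C); the kinetic facial preference at C2 is not secure, but the 2β-alcohol trans to the C1 methyl is the equatorial, hydrogen-bonded α-ketol, so any 2α-epimer converges on it through the enediolate on brief DBU treatment.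

## Compound list

1 | 3-methylbut-3-en-2-one | CC(=O)C(C)=C | starting material
2 | 3-methyl-2-(trimethylsilyloxy)buta-1,3-diene | C=C(O[Si](C)(C)C)C(C)=C | intermediate
3 | 1-bromo-3-methylbut-3-en-2-one | BrCC(=O)C(C)=C | intermediate
4 | (R)-5-methylcyclohex-2-en-1-one | O=C1C=CC[C@@H](C)C1 | starting material
5 | potassium (5S)-5-methylcyclohexa-1,3-dien-1-olate | C1[C@@H](C)CC(O[K])=CC=1 | intermediate
6 | (5S)-1-(tert-butyldimethylsilyloxy)-5-methylcyclohexa-1,3-diene | C1[C@@H](C)CC(O[Si](C)(C)C(C)(C)C)=CC=1 | intermediate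
7 | 6-bromo-3-(tert-butyldimethylsilyloxy)-1α,6-dimethyl-1,2,4a,5,6,8a-hexahydronaphthalen-7(8H)-one (cis-fused, 4aα-H, 8aα-H, C6 epimers) | C1[C@@H]2[C@@H](C)CC(O[Si](C)(C)C(C)(C)C)=C[C@@H]2CC(C)(Br)C1=O | intermediate
8 | 3-(tert-butyldimethylsilyloxy)-1α,6-dimethyl-1,2,4a,8a-tetrahydronaphthalen-7(8H)-one (cis-fused, 4aα-H, 8aα-H) | C1[C@@H]2[C@@H](C)CC(O[Si](C)(C)C(C)(C)C)=C[C@@H]2C=C(C)C1=O | intermediate
9 | sodium 3-(tert-butyldimethylsilyloxy)-1α,6-dimethyl-1,2,4a,8a-tetrahydronaphthalen-7-olate (C7=C8 enolate of 8) | C=1[C@@H]2[C@@H](C)CC(O[Si](C)(C)C(C)(C)C)=C[C@@H]2C=C(C)C=1O[Na] | intermediate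
10 | 3-(tert-butyldimethylsilyloxy)-8α-hydroxy-1α,6-dimethyl-1,2,4a,8a-tetrahydronaphthalen-7(8H)-one (4aα-H, 8aα-H) | O[C@H]1[C@@H]2[C@@H](C)CC(O[Si](C)(C)C(C)(C)C)=C[C@@H]2C=C(C)C1=O | intermediate
11 | 8β-acetoxy-3-(tert-butyldimethylsilyloxy)-1α,6-dimethyl-1,2,4a,8a-tetrahydronaphthalen-7(8H)-one (4aα-H, 8aα-H) | CC(=O)O[C@@H]1[C@@H]2[C@@H](C)CC(O[Si](C)(C)C(C)(C)C)=C[C@@H]2C=C(C)C1=O | intermediate
12 | 8β-acetoxy-3-(tert-butyldimethylsilyloxy)-1α,6-dimethyl-1,2,4a,7,8,8a-hexahydronaphthalen-7β-ol (4aα-H, 8aα-H) | CC(=O)O[C@@H]1[C@@H]2[C@@H](C)CC(O[Si](C)(C)C(C)(C)C)=C[C@@H]2C=C(C)[C@@H]1O | intermediate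
13 | 7β,8β-diacetoxy-3-(tert-butyldimethylsilyloxy)-1α,6-dimethyl-1,2,4a,7,8,8a-hexahydronaphthalene (4aα-H, 8aα-H) | CC(=O)O[C@@H]1[C@@H]2[C@@H](C)CC(O[Si](C)(C)C(C)(C)C)=C[C@@H]2C=C(C)[C@@H]1OC(C)=O | intermediate
14 | 2,2-dimethoxypropane | COC(C)(C)OC | starting material
15 | 7β,8β-diacetoxy-4-(2-methoxypropan-2-yl)-1α,6-dimethyl-1,2,4a,7,8,8a-hexahydronaphthalen-3(4H)-one (4aα-H, 8aα-H, C4 epimers) | CC(=O)O[C@@H]1[C@@H]2[C@@H](C)CC(=O)C(C(C)(C)OC)[C@@H]2C=C(C)[C@@H]1OC(C)=O | intermediate
16 | 7β,8β-diacetoxy-1α,6-dimethyl-4-(propan-2-ylidene)-1,2,4a,7,8,8a-hexahydronaphthalen-3(4H)-one (4aα-H, 8aα-H) | CC(=O)O[C@@H]1[C@@H]2[C@@H](C)CC(=O)C(=C(C)C)[C@@H]2C=C(C)[C@@H]1OC(C)=O | intermediate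
17 | sodium C2=C3 enolate of 16 (7β,8β-diacetoxy-1α,6-dimethyl-4-(propan-2-ylidene)-1,4,4a,7,8,8a-hexahydronaphthalen-3-olate) | CC(=O)O[C@@H]1[C@@H]2[C@@H](C)C=C(O[Na])C(=C(C)C)[C@@H]2C=C(C)[C@@H]1OC(C)=O | intermediate
18 | (1R,2S,4aR,7S,8R,8aS)-7,8-diacetoxy-2-hydroxy-1,6-dimethyl-4-(propan-2-ylidene)-1,2,4a,7,8,8a-hexahydronaphthalen-3(4H)-one (1α-Me, 2β-OH, 7β,8β-OAc, 4aα-H, 8aα-H) | CC(=O)O[C@@H]1[C@@H]2[C@@H](C)[C@H](O)C(=O)C(=C(C)C)[C@@H]2C=C(C)[C@@H]1OC(C)=O | target

## Step count and risks

Total: 9 steps (step 1 is a one-step side branch). Longest linear sequence: 8 steps (4 → 18, steps 2–9).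

**Step 3 (radical annulation).** The silyloxyallyl radical may be oxidised or brominated before it cyclises, giving the uncyclised γ-alkylated enone. Diene 6 and vinyl ketone 3 may also undergo a background Diels–Alder reaction, and the facial selectivity at C8a may be only moderate. The fallback sets out from 3 and 6 and returns at 8, replacing copper-mediated bromine transfer by a metal-free degenerative xanthate transfer. Bromide 3 is treated with EtOC(S)SK in acetone at 0 °C to give S-(3-methyl-2-oxobut-3-en-1-yl) O-ethyl carbonodithioate F1. F1 and 6 are combined under Et3B/air at 23 °C (or dilauroyl peroxide), where the same addition/6-endo sequence ends by xanthate transfer to the tertiary radical and gives the cis-fused tertiary xanthate 3-(tert-butyldimethylsilyloxy)-6-(ethoxycarbonothioylthio)-1α,6-dimethyl-1,2,4a,5,6,8a-hexahydronaphthalen-7(8H)-one F2. DBU or brief heating in toluene then eliminates the xanthate to give 8.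

**Step 2 (linear dienol ether).** The cross-conjugated α′-isomer may form, or the enolate may add to unreacted enone. The fallback sets out from 4 and returns at 6 through an acid-equilibrated enol ester. Enone 4 is heated with isopropenyl acetate and catalytic p-TsOH, with removal of acetone, to give the thermodynamic (5S)-5-methylcyclohexa-1,3-dien-1-yl acetate F3, which is purified from the minor 2-acetoxy isomer. MeLi (2 equiv, DME, 0 °C) cleaves the ester regiospecifically to lithium (5S)-5-methylcyclohexa-1,3-dien-1-olate F4, which is silylated in the same flask with TBSCl/DMPU to 6.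

**Step 5 (Mitsunobu inversion at a hindered α-ketol).** Conversion may be low, or an enol derivative may form. The fallback sets out from 10 and returns at 13 by redox inversion instead of substitution. Ketol 10 is oxidised with Dess–Martin periodinane (CH2Cl2, 0 °C) to 3-(tert-butyldimethylsilyloxy)-1α,6-dimethyl-1,2,4a,8a-tetrahydronaphthalene-7,8-dione F5, which is used cold and crude to limit enolisation towards C8a. NaBH4/CeCl3·7H2O (MeOH, −78 °C) reduces both carbonyls from the open α-face to 3-(tert-butyldimethylsilyloxy)-1α,6-dimethyl-1,2,4a,7,8,8a-hexahydronaphthalene-7β,8β-diol F6. Ac2O/pyridine/DMAP then gives 13, bypassing steps 5–7.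

Further compounds
F1 | step 3 | S-(3-methyl-2-oxobut-3-en-1-yl) O-ethyl carbonodithioate | CCOC(=S)SCC(=O)C(C)=C
F2 | step 3 | 3-(tert-butyldimethylsilyloxy)-6-(ethoxycarbonothioylthio)-1α,6-dimethyl-1,2,4a,5,6,8a-hexahydronaphthalen-7(8H)-one (cis-fused, 4aα-H, 8aα-H, C6 epimers) | C1[C@@H]2[C@@H](C)CC(O[Si](C)(C)C(C)(C)C)=C[C@@H]2CC(C)(SC(=S)OCC)C1=O
F3 | step 2 | (5S)-5-methylcyclohexa-1,3-dien-1-yl acetate | C1[C@@H](C)CC(OC(C)=O)=CC=1
F4 | step 2 | lithium (5S)-5-methylcyclohexa-1,3-dien-1-olate | C1[C@@H](C)CC(O[Li])=CC=1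
F5 | step 5 | 3-(tert-butyldimethylsilyloxy)-1α,6-dimethyl-1,2,4a,8a-tetrahydronaphthalene-7,8-dione (4aα-H, 8aα-H) | O=C1[C@@H]2[C@@H](C)CC(O[Si](C)(C)C(C)(C)C)=C[C@@H]2C=C(C)C1=O
F6 | step 5 | 3-(tert-butyldimethylsilyloxy)-1α,6-dimethyl-1,2,4a,7,8,8a-hexahydronaphthalene-7β,8β-diol (4aα-H, 8aα-H) | O[C@@H]1[C@@H]2[C@@H](C)CC(O[Si](C)(C)C(C)(C)C)=C[C@@H]2C=C(C)[C@@H]1O
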